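**Retrosynthetic overview**

1. Target locants: ring C1 (CMe2), C2 (CHBr), C3 (CH2), C4 (CHCl), C5 (ring carbon of the alkylidene), C6 (CHCl next to C1); side chain C7 (=CH), C8 (CH2Br). The cyclohexane ring has a latent mirror plane through C1 and C4 (C2/C6 both carry a halogen next to CMe2, C3/C5 flank C4), so it is a masked 4,4-dimethylcyclohexa-2,5-dienone.
2. Key disconnection: C2–C3 and C5–C6 are made together by a [3+3] annulation of two mirror-symmetric three-carbon units, 2,2-dimethylpropanedial (C6–C1–C2) and the 1,3-dianion of a 2-oxopropylphosphonate (C3–C4–C5): γ-aldol, then intramolecular Horner–Wadsworth–Emmons olefination; dehydration gives the dienone.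
3. Symmetry is broken by copper-catalysed asymmetric β-borylation (boron at C2), and a CBS reduction sets C4–OH. C4 then relays configuration to C5/C6 through a chlorine-atom-transfer radical cyclisation of its dichloroacetate (C5–C7 bond, C6–Cl and a γ-lactone in one event), and back to C2 through a radical bromodeboronation.
4. The temporary butenolide (O on C4, carbonyl = C8) fixes the C5=C7 geometry (C8 cis to C4). It is reduced open, C4–OH is replaced by chloride with inversion and C8–OH by bromide.
5. Ring order: carbocycle first (step 2), temporary lactone second (step 7, opened in step 10).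

Key step: step 2

Remark on the chemistry: the borylation ligand is available in either hand, and the one that gives (5S)-10 is used in step 4. The sense of induction in step 5 is assumed from the usual models for cyclohexenones; the oxazaborolidine is available in either hand should the sense be opposite.

**Step 1**
Reactants: 1 2,2-dimethylpropane-1,3-diol
Product: 2 2,2-dimethylpropanedial
Conditions: (COCl)2, DMSO, CH2Cl2, −78 °C; Et3N, −78 → 0 °C; 2 carried on as a dried solution
Reagents that add atoms: none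
Why: Swern oxidation of both primary alcohols; the dialdehyde has no α-hydrogen and so cannot enolise or self-condense, and it is kept in solution because it is volatile and hydrates easily.

**Step 2**
Reactants: 2 2,2-dimethylpropanedial; 3 dimethyl (2-oxopropyl)phosphonate
Product: 6 rac-5-hydroxy-4,4-dimethylcyclohex-2-en-1-one, via phosphonate dianion 4 (not isolated), via aldolate 5 (not isolated)
Conditions: 3, NaH, THF, 0 °C; n-BuLi, 0 °C; slow addition to 2, THF, −78 → 23 °C; aq NH4Cl
Reagents that add atoms: none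
Why: The γ-carbanion of dianion 4 adds to one of the two equivalent formyl groups of 2 (aldol), and the phosphonate-stabilised carbanion that remains in 5 then closes the ring on the second formyl group by an intramolecular Horner–Wadsworth–Emmons olefination; the closest known reaction types are the γ-aldol of β-ketophosphonate 1,3-dianions and HWE cyclohexenone annulation. The six-membered ring is closed by 6-exo-trig attack of the phosphonate carbanion on the aldehyde followed by syn elimination of dimethyl phosphate, and the ring enforces the cis ring alkene. The only new stereocentre, the carbinol carbon of 6, is formed without control and is erased in step 3. The step needs mono-addition and ring closure over oligomerisation: both partners are three-carbon units with a mirror plane so no regiochemistry arises, 2 cannot enolise, the hard γ-carbanion reacts before the soft phosphonate anion, and after the first addition the second formyl group is reached intramolecularly through a six-membered transition state. After steps 3 and 4 the two bonds made here are the C2–C3 and C5–C6 bonds of the target.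

**Step 3**
Reactants: 6 rac-5-hydroxy-4,4-dimethylcyclohex-2-en-1-one
Product: 8 4,4-dimethylcyclohexa-2,5-dien-1-one, via mesylate 7 (not isolated)
Conditions: MsCl, Et3N, CH2Cl2, 0 → 23 °C
Reagents that add atoms: none
Why: Mesylation followed by E1cB elimination across the α′-CH2/β-carbinol unit gives the cross-conjugated dienone; the stereocentre of 6 is removed and the product has a mirror plane through C1 and C4.

**Step 4**
Reactants: 8 4,4-dimethylcyclohexa-2,5-dien-1-one
Product: 10 (5S)-4,4-dimethyl-5-(4,4,5,5-tetramethyl-1,3,2-dioxaborolan-2-yl)cyclohex-2-en-1-one, via boron enolate 9 (not isolated)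
Conditions: B2pin2 (1.0 equiv), CuCl (5 mol %), NaOt-Bu (6 mol %), 1-[2-(diphenylphosphino)ferrocenyl]ethyldicyclohexylphosphine (Josiphos, 6 mol %, whichever enantiomer delivers the 5S product), THF, 0 °C, no protic additive; aq NH4Cl
Reagents that add atoms: bis(pinacolato)diboron CC1(C)OB(OC1(C)C)B1OC(C)(C)C(C)(C)O1
Why: Copper-catalysed conjugate borylation; the two enone arms of 8 are homotopic and the chiral bisphosphine–copper boryl complex selects one alkene face (desymmetrisation), which sets C2, while under aprotic conditions the adduct stays as boron enolate 9 so that the second arm is not an enone until work-up.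

**Step 5**
Reactants: 10 (5S)-4,4-dimethyl-5-(pinacolboryl)cyclohex-2-en-1-one
Product: 11 (1R,5S)-4,4-dimethyl-5-(4,4,5,5-tetramethyl-1,3,2-dioxaborolan-2-yl)cyclohex-2-en-1-ol
Conditions: (S)-1-methyl-3,3-diphenyltetrahydro-1H,3H-pyrrolo[1,2-c][1,3,2]oxazaborole ((S)-Me-CBS, 15 mol %), BH3·SMe2, THF, −30 °C; MeOH
Reagents that add atoms: none
Why: Corey–Bakshi–Shibata reduction, 1,2-selective; the oxazaborolidine binds the ketone anti to the alkenyl arm (large group) and should deliver hydride to give the (R)-carbinol, hydroxyl cis to boron, under catalyst control, so that C4 now carries the absolute configuration for the rest of the route.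

**Step 6**
Reactants: 11 (1R,5S)-4,4-dimethyl-5-(pinacolboryl)cyclohex-2-en-1-ol
Product: 12 (1R,5S)-4,4-dimethyl-5-(4,4,5,5-tetramethyl-1,3,2-dioxaborolan-2-yl)cyclohex-2-en-1-yl 2,2-dichloroacetate
Conditions: Cl2CHCOCl, pyridine, DMAP (cat.), CH2Cl2, 0 °C
Reagents that add atoms: dichloroacetyl chloride ClC(Cl)C(Cl)=O
Why: Acylation of the secondary allylic alcohol without breaking the C–O bond; it installs the two-carbon radical precursor that becomes C7 and C8.

**Step 7**
Reactants: 12 (1R,5S)-4,4-dimethyl-5-(pinacolboryl)cyclohex-2-en-1-yl 2,2-dichloroacetate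
Product: 13 (3aR,4S,6S,7aR)-3,4-dichloro-5,5-dimethyl-6-(4,4,5,5-tetramethyl-1,3,2-dioxaborolan-2-yl)hexahydro-1-benzofuran-2(3H)-one (both C3 epimers)
Conditions: CuCl (30 mol %), tris(2-pyridylmethyl)amine (30 mol %), ClCH2CH2Cl, 80 °C, degassed
Reagents that add atoms: none
Why: Kharasch-type atom-transfer radical cyclisation, as known for allylic polychloroacetates: monovalent copper abstracts one chlorine, the α-chloro ester radical closes 5-exo-trig onto C5 on the face of the ester oxygen (cis-fused γ-lactone, C5 set by the tether), and the C6 radical takes chlorine back from the divalent copper chloride complex anti to the new C5–C7 bond (C6 set by substrate control), so the neopentylic C–Cl bond is made without substitution at a hindered carbon.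

**Step 8**
Reactants: 13 (3aR,4S,6S,7aR)-3,4-dichloro-5,5-dimethyl-6-(pinacolboryl)hexahydro-1-benzofuran-2(3H)-one
Product: 14 (4R,6S,7aR)-4-chloro-5,5-dimethyl-6-(4,4,5,5-tetramethyl-1,3,2-dioxaborolan-2-yl)-5,6,7,7a-tetrahydro-1-benzofuran-2(4H)-one
Conditions: DBU (1.2 equiv), CH2Cl2, 0 °C, short reaction time
Reagents that add atoms: none
Why: Base-induced dehydrochlorination of the α-chloro lactone gives the butenolide; both C7 epimers converge, the C6 chloride has no antiperiplanar hydrogen, and the five-membered ring fixes C8 cis to C4 across the C5=C7 bond.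

**Step 9**
Reactants: 14 (4R,6S,7aR)-4-chloro-5,5-dimethyl-6-(pinacolboryl)-5,6,7,7a-tetrahydro-1-benzofuran-2(4H)-one
Product: 15 (4S,6S,7aR)-6-bromo-4-chloro-5,5-dimethyl-5,6,7,7a-tetrahydro-1-benzofuran-2(4H)-one
Conditions: TsBr (1.5 equiv), 2-methoxy-1,3,2-benzodioxaborole (0.3 equiv), TfOH (1 mol %), di-tert-butyl hyponitrite (5 mol %), benzene, 70 °C
Reagents that add atoms: 4-methylbenzenesulfonyl bromide Cc1ccc(cc1)S(=O)(=O)Br
Why: Radical-chain deboronative bromination (transesterification to the catechol boronic ester, homolytic substitution at boron by the sulfonyl radical, bromine-atom transfer to the C2 radical); the fused butenolide holds the lactone C–O bond equatorial and the C6–Cl bond axial, so the bromine donor should approach the planar C2 radical anti to the 1,3-diaxial chlorine and give the equatorial bromide cis to the lactone oxygen, whatever the configuration of the C–B bond.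

**Step 10**
Reactants: 15 (4S,6S,7aR)-6-bromo-4-chloro-5,5-dimethyl-5,6,7,7a-tetrahydro-1-benzofuran-2(4H)-one
Product: 16 (1R,2E,3S,5S)-5-bromo-3-chloro-2-(2-hydroxyethylidene)-4,4-dimethylcyclohexan-1-ol
Conditions: i-Bu2AlH (3.5 equiv), CH2Cl2, −78 → 0 °C; aq KNaC4H4O6 (potassium sodium tartrate)
Reagents that add atoms: none
Why: Hydride reduction of the lactone through the lactol to the ene-1,4-diol; the trisubstituted alkene keeps the geometry fixed by the ring and the secondary halides are inert to i-Bu2AlH at low temperature.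

**Step 11**
Reactants: 16 (1R,2E,3S,5S)-5-bromo-3-chloro-2-(2-hydroxyethylidene)-4,4-dimethylcyclohexan-1-ol
Product: 17 (1R,2E,3S,5S)-5-bromo-2-{2-[(tert-butyldimethylsilyl)oxy]ethylidene}-3-chloro-4,4-dimethylcyclohexan-1-ol
Conditions: TBSCl (1.05 equiv), imidazole, CH2Cl2, 0 °C
Reagents that add atoms: tert-butyldimethylsilyl chloride CC(C)(C)[Si](C)(C)Cl
Why: Silylation is selective for the primary allylic hydroxyl over the hindered secondary one; masking it also prevents dihydrofuran formation in the next step.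

**Step 12**
Reactants: 17 (1R,2E,3S,5S)-5-bromo-2-{2-[(tert-butyldimethylsilyl)oxy]ethylidene}-3-chloro-4,4-dimethylcyclohexan-1-ol
Product: 18 tert-butyl{[(2E)-2-[(2S,4S,6S)-4-bromo-2,6-dichloro-3,3-dimethylcyclohexylidene]ethyl]oxy}dimethylsilane
Conditions: PPh3, hexachloroacetone, CH2Cl2, 0 °C
Reagents that add atoms: hexachloroacetone ClC(Cl)(Cl)C(=O)C(Cl)(Cl)Cl
Why: Appel-type chlorination under neutral conditions; the alkoxyphosphonium group, axial to relieve allylic strain, is displaced by chloride in an SN2 step with inversion, which turns the (R)-carbinol into the (S)-chloride cis to the C6 chloride.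

**Step 13**
Reactants: 18 tert-butyl{[(2E)-2-[(2S,4S,6S)-4-bromo-2,6-dichloro-3,3-dimethylcyclohexylidene]ethyl]oxy}dimethylsilane
Product: 19 (2E)-2-[(2S,4S,6S)-4-bromo-2,6-dichloro-3,3-dimethylcyclohexylidene]ethan-1-ol
Conditions: HF·pyridine, THF, 0 °C
Reagents that add atoms: none
Why: Fluoride cleavage of the silyl ether under acidic, non-basic conditions that leave the three carbon–halogen bonds untouched.

**Step 14**
Reactants: 19 (2E)-2-[(2S,4S,6S)-4-bromo-2,6-dichloro-3,3-dimethylcyclohexylidene]ethan-1-ol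
Product: 20 (2S,3E,4S,6S)-6-bromo-3-(2-bromoethylidene)-2,4-dichloro-1,1-dimethylcyclohexane
Conditions: CBr4, PPh3, CH2Cl2, 0 °C
Reagents that add atoms: carbon tetrabromide BrC(Br)(Br)Br
Why: Appel bromination of the primary allylic alcohol by SN2 displacement at the unhindered CH2, without allylic transposition, completes the target.

**Compound list**

1 | 2,2-dimethylpropane-1,3-diol | OCC(C)(C)CO | starting material
2 | 2,2-dimethylpropanedial | O=CC(C)(C)C=O | intermediate
3 | dimethyl (2-oxopropyl)phosphonate | COP(=O)(OC)CC(C)=O | starting material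
4 | sodium lithium 1,3-dianion of dimethyl (2-oxopropyl)phosphonate | [Na+].[Li+].COP(=O)(OC)[CH-]C(=O)[CH2-] | intermediate
5 | dianion (alkoxide and phosphonate carbanion) of dimethyl (4-hydroxy-5,5-dimethyl-2,6-dioxohexyl)phosphonate, racemic | [Na+].[Li+].COP(=O)(OC)[CH-]C(=O)CC([O-])C(C)(C)C=O | intermediate
6 | rac-5-hydroxy-4,4-dimethylcyclohex-2-en-1-one | CC1(C)C=CC(=O)CC1O | intermediate
7 | rac-2,2-dimethyl-5-oxocyclohex-3-en-1-yl methanesulfonate | CC1(C)C=CC(=O)CC1OS(C)(=O)=O | intermediate
8 | 4,4-dimethylcyclohexa-2,5-dien-1-one | CC1(C)C=CC(=O)C=C1 | intermediate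
9 | 2-{[(3S)-4,4-dimethyl-3-(4,4,5,5-tetramethyl-1,3,2-dioxaborolan-2-yl)cyclohexa-1,5-dien-1-yl]oxy}-4,4,5,5-tetramethyl-1,3,2-dioxaborolane | CC1(C)[C@@H](B2OC(C)(C)C(C)(C)O2)C=C(OB2OC(C)(C)C(C)(C)O2)C=C1 | intermediate
10 | (5S)-4,4-dimethyl-5-(4,4,5,5-tetramethyl-1,3,2-dioxaborolan-2-yl)cyclohex-2-en-1-one | CC1(C)[C@@H](B2OC(C)(C)C(C)(C)O2)CC(=O)C=C1 | intermediate
11 | (1R,5S)-4,4-dimethyl-5-(4,4,5,5-tetramethyl-1,3,2-dioxaborolan-2-yl)cyclohex-2-en-1-ol | CC1(C)[C@@H](B2OC(C)(C)C(C)(C)O2)C[C@@H](O)C=C1 | intermediate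
12 | (1R,5S)-4,4-dimethyl-5-(4,4,5,5-tetramethyl-1,3,2-dioxaborolan-2-yl)cyclohex-2-en-1-yl 2,2-dichloroacetate | CC1(C)[C@@H](B2OC(C)(C)C(C)(C)O2)C[C@@H](OC(=O)C(Cl)Cl)C=C1 | intermediate
13 | (3aR,4S,6S,7aR)-3,4-dichloro-5,5-dimethyl-6-(4,4,5,5-tetramethyl-1,3,2-dioxaborolan-2-yl)hexahydro-1-benzofuran-2(3H)-one, C3 epimers | CC1(C)[C@@H](B3OC(C)(C)C(C)(C)O3)C[C@H]2OC(=O)C(Cl)[C@H]2[C@@H]1Cl | intermediate
14 | (4R,6S,7aR)-4-chloro-5,5-dimethyl-6-(4,4,5,5-tetramethyl-1,3,2-dioxaborolan-2-yl)-5,6,7,7a-tetrahydro-1-benzofuran-2(4H)-one | CC1(C)[C@@H](B3OC(C)(C)C(C)(C)O3)C[C@H]2OC(=O)C=C2[C@@H]1Cl | intermediate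
15 | (4S,6S,7aR)-6-bromo-4-chloro-5,5-dimethyl-5,6,7,7a-tetrahydro-1-benzofuran-2(4H)-one | CC1(C)[C@@H](Br)C[C@H]2OC(=O)C=C2[C@@H]1Cl | intermediate
16 | (1R,2E,3S,5S)-5-bromo-3-chloro-2-(2-hydroxyethylidene)-4,4-dimethylcyclohexan-1-ol | CC1(C)[C@@H](Br)C[C@@H](O)/C(=C\CO)[C@@H]1Cl | intermediate
17 | (1R,2E,3S,5S)-5-bromo-2-{2-[(tert-butyldimethylsilyl)oxy]ethylidene}-3-chloro-4,4-dimethylcyclohexan-1-ol | CC1(C)[C@@H](Br)C[C@@H](O)/C(=C\CO[Si](C)(C)C(C)(C)C)[C@@H]1Cl | intermediate
18 | tert-butyl{[(2E)-2-[(2S,4S,6S)-4-bromo-2,6-dichloro-3,3-dimethylcyclohexylidene]ethyl]oxy}dimethylsilane | CC1(C)[C@@H](Br)C[C@H](Cl)/C(=C\CO[Si](C)(C)C(C)(C)C)[C@@H]1Cl | intermediate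
19 | (2E)-2-[(2S,4S,6S)-4-bromo-2,6-dichloro-3,3-dimethylcyclohexylidene]ethan-1-ol | CC1(C)[C@@H](Br)C[C@H](Cl)/C(=C\CO)[C@@H]1Cl | intermediate
20 | (2S,3E,4S,6S)-6-bromo-3-(2-bromoethylidene)-2,4-dichloro-1,1-dimethylcyclohexane | CC1(C)[C@@H](Br)C[C@H](Cl)/C(=C\CBr)[C@@H]1Cl | target

**Totals**

Total step count: 14. Longest linear sequence: 14 steps (1 → 20; 3 enters at step 2).

**Steps most likely to fail, with fallbacks**

Step 7. Chlorine-atom abstraction from a dichloroacetate is slow and the ester spends little time in the rotamer that can cyclise, so hydrodechlorination or telomerisation may outrun ring closure, and the chlorine return to C6 may lose facial control. Fallback: setting out from 11, acylation with Cl3CCOCl and pyridine gives (1R,5S)-4,4-dimethyl-5-(4,4,5,5-tetramethyl-1,3,2-dioxaborolan-2-yl)cyclohex-2-en-1-yl 2,2,2-trichloroacetate F1. This is the more easily reduced substrate class with the closest precedent for chlorine-atom-transfer lactonisation (CuCl with 2,2′-bipyridine, ClCH2CH2Cl, 80 °C, or RuCl2(PPh3)3, benzene, 140 °C). The cyclised (3aR,4S,6S,7aR)-3,3,4-trichloro-5,5-dimethyl-6-(4,4,5,5-tetramethyl-1,3,2-dioxaborolan-2-yl)hexahydro-1-benzofuran-2(3H)-one F2 is then taken down one oxidation level with zinc dust in AcOH at 0 °C, which removes one chlorine α to the carbonyl only, and the route is rejoined at 13.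

Step 9. Face discrimination in bromine transfer to the planar C2 radical may be insufficient, or the sulfonyl radical chain may stall. Fallback (ionic and stereospecific instead of substrate-controlled): setting out from 8, borylation with the antipode of the ligand chosen in step 4 gives (5R)-4,4-dimethyl-5-(4,4,5,5-tetramethyl-1,3,2-dioxaborolan-2-yl)cyclohex-2-en-1-one F3. The same CBS reduction gives (1R,5R)-4,4-dimethyl-5-(4,4,5,5-tetramethyl-1,3,2-dioxaborolan-2-yl)cyclohex-2-en-1-ol F4, and TBSCl with imidazole gives tert-butyl{[(1R,5R)-4,4-dimethyl-5-(4,4,5,5-tetramethyl-1,3,2-dioxaborolan-2-yl)cyclohex-2-en-1-yl]oxy}dimethylsilane F5. Addition of 3,5-bis(trifluoromethyl)phenyllithium (THF, −78 °C) and then N-bromosuccinimide replaces boron by bromine with inversion, the known stereospecific halogenation of secondary boronic esters through their aryl boronate complexes, to give {[(1R,5S)-5-bromo-4,4-dimethylcyclohex-2-en-1-yl]oxy}(tert-butyl)dimethylsilane F6. HF·pyridine gives (1R,5S)-5-bromo-4,4-dimethylcyclohex-2-en-1-ol F7, and Cl2CHCOCl with pyridine gives (1R,5S)-5-bromo-4,4-dimethylcyclohex-2-en-1-yl 2,2-dichloroacetate F8. The CuCl/tris(2-pyridylmethyl)amine cyclisation gives (3aR,4S,6S,7aR)-6-bromo-3,4-dichloro-5,5-dimethylhexahydro-1-benzofuran-2(3H)-one F9, and DBU rejoins the route at 15.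

Step 2. The dialdehyde may take up two dianions or oligomerise, or olefination may occur between molecules before the aldol, which gives an (E)-enone that cannot close. Fallback (neutral aldol chemistry in two operations instead of the phosphonate domino): setting out from 2, a Mukaiyama aldol with one equivalent of isopropenyloxytrimethylsilane (BF3·OEt2, CH2Cl2, −78 °C; aqueous acid work-up) gives 3-hydroxy-2,2-dimethyl-5-oxohexanal F10. p-TsOH in refluxing benzene with removal of water then effects the intramolecular aldol condensation of the methyl ketone onto the remaining formyl group and the β-elimination of water, and the route is rejoined at 8.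

**Further compounds**

F1 | step 7 | (1R,5S)-4,4-dimethyl-5-(4,4,5,5-tetramethyl-1,3,2-dioxaborolan-2-yl)cyclohex-2-en-1-yl 2,2,2-trichloroacetate | CC1(C)[C@@H](B2OC(C)(C)C(C)(C)O2)C[C@@H](OC(=O)C(Cl)(Cl)Cl)C=C1
F2 | step 7 | (3aR,4S,6S,7aR)-3,3,4-trichloro-5,5-dimethyl-6-(4,4,5,5-tetramethyl-1,3,2-dioxaborolan-2-yl)hexahydro-1-benzofuran-2(3H)-one | CC1(C)[C@@H](B3OC(C)(C)C(C)(C)O3)C[C@H]2OC(=O)C(Cl)(Cl)[C@H]2[C@@H]1Cl
F3 | step 9 | (5R)-4,4-dimethyl-5-(4,4,5,5-tetramethyl-1,3,2-dioxaborolan-2-yl)cyclohex-2-en-1-one | CC1(C)[C@H](B2OC(C)(C)C(C)(C)O2)CC(=O)C=C1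
F4 | step 9 | (1R,5R)-4,4-dimethyl-5-(4,4,5,5-tetramethyl-1,3,2-dioxaborolan-2-yl)cyclohex-2-en-1-ol | CC1(C)[C@H](B2OC(C)(C)C(C)(C)O2)C[C@@H](O)C=C1
F5 | step 9 | tert-butyl{[(1R,5R)-4,4-dimethyl-5-(4,4,5,5-tetramethyl-1,3,2-dioxaborolan-2-yl)cyclohex-2-en-1-yl]oxy}dimethylsilane | CC1(C)[C@H](B2OC(C)(C)C(C)(C)O2)C[C@@H](O[Si](C)(C)C(C)(C)C)C=C1
F6 | step 9 | {[(1R,5S)-5-bromo-4,4-dimethylcyclohex-2-en-1-yl]oxy}(tert-butyl)dimethylsilane | CC1(C)[C@@H](Br)C[C@@H](O[Si](C)(C)C(C)(C)C)C=C1
F7 | step 9 | (1R,5S)-5-bromo-4,4-dimethylcyclohex-2-en-1-ol | CC1(C)[C@@H](Br)C[C@@H](O)C=C1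
F8 | step 9 | (1R,5S)-5-bromo-4,4-dimethylcyclohex-2-en-1-yl 2,2-dichloroacetate | CC1(C)[C@@H](Br)C[C@@H](OC(=O)C(Cl)Cl)C=C1
F9 | step 9 | (3aR,4S,6S,7aR)-6-bromo-3,4-dichloro-5,5-dimethylhexahydro-1-benzofuran-2(3H)-one, C3 epimers | CC1(C)[C@@H](Br)C[C@H]2OC(=O)C(Cl)[C@H]2[C@@H]1Cl
F10 | step 2 | rac-3-hydroxy-2,2-dimethyl-5-oxohexanal | CC(=O)CC(O)C(C)(C)C=O
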